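**Retrosynthetic overview**

- The strategy rests on C2 of the pyranone ring (ring C): a lone CH between O1 and C3 at the acetal oxidation level. It is traced back to the O–CH2–O carbon of a methoxymethyl ether on the C8a oxygen, and the C2–C3 bond is made last by rhodium carbenoid C–H insertion of an α-aryl-α-diazo ketone, followed by loss of methanol.
- The diazo ketone comes by diazo transfer from a deoxybenzoin, whose C3–C4 bond is made from ring A aldehyde 8 and the ring B benzylzinc reagent 15.
- Ring A: phloroglucinol and acrylic acid give a dihydrocoumarin whose lactone masks one oxygen ortho to the side chain. Both free phenols become MOM ethers, MeMgBr opens the lactone, and the one phenol set free directs the formylation (C4–C4a), so the acetal para to the side chain ends up ortho to the carbonyl without any selective monoprotection.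
- The second MOM group (C7 oxygen) is meta to the acyl carbon and is a spectator; after the key step it is exchanged with a silyl triflate and 2,2'-bipyridyl, and fluoride then removes the silyl groups.
- Order of rings: temporary lactone ring (steps 1 to 3), pyran ring D on fragment B (step 7), ring C last (step 14).

Key step: step 14

Remark on the chemistry: carbinol 16 (one stereocentre) is formed as a racemate and isoflavanone 19 (two stereocentres) as a diastereomer mixture; these centres are erased in steps 12 and 14, and the target has no stereocentre.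

**Route**

Step 1
Reactants: 1 phloroglucinol; 2 acrylic acid
Product: 3 5,7-dihydroxychroman-2-one
Conditions: Amberlyst 15, toluene, 110 °C
Reagents that add atoms: none
Why: Acid-catalysed Friedel–Crafts conjugate hydroarylation of acrylic acid by the highly nucleophilic phloroglucinol, followed by lactonisation onto an ortho hydroxyl, should give the dihydrocoumarin, and the three ring positions are equivalent so no regiochemical question arises.

Step 2
Reactants: 3 5,7-dihydroxychroman-2-one
Product: 4 5,7-bis(methoxymethoxy)chroman-2-one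
Conditions: MOMCl, i-Pr2NEt, CH2Cl2, 0 to 25 °C
Reagents that add atoms: chloromethyl methyl ether, COCCl
Why: O-Alkylation of both free phenols with the chloromethyl ether under a non-nucleophilic amine base leaves the aryl lactone intact, and because both phenols take the same group no selectivity is required.

Step 3
Reactants: 4 5,7-bis(methoxymethoxy)chroman-2-one
Product: 5 2-(3-hydroxy-3-methylbutyl)-3,5-bis(methoxymethoxy)phenol
Conditions: MeMgBr (excess), THF, 0 to 25 °C; aq NH4Cl
Reagents that add atoms: methylmagnesium bromide, C[Mg]Br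
Why: Double Grignard addition to the aryl lactone gives the dimethyl carbinol and releases exactly one phenol, the one ortho to the side chain, while the MOM ethers are inert.

Step 4
Reactants: 5 2-(3-hydroxy-3-methylbutyl)-3,5-bis(methoxymethoxy)phenol
Product: 6 2-hydroxy-3-(3-hydroxy-3-methylbutyl)-4,6-bis(methoxymethoxy)benzaldehyde
Conditions: MgCl2, Et3N, (CH2O)n, THF, 65 °C; aq NH4Cl
Reagents that add atoms: paraformaldehyde (formaldehyde), C=O
Why: Magnesium-phenoxide-directed ortho-formylation (Casnati–Skattebøl reaction) can only reach the single free position ortho to the free phenol, which places the aldehyde between that phenol and the MOM ether para to the side chain, a second formaldehyde serving as hydride acceptor.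

Step 5
Reactants: 6 2-hydroxy-3-(3-hydroxy-3-methylbutyl)-4,6-bis(methoxymethoxy)benzaldehyde
Product: 7 2-(tert-butyldimethylsilyloxy)-3-(3-hydroxy-3-methylbutyl)-4,6-bis(methoxymethoxy)benzaldehyde
Conditions: TBSCl, imidazole, DMAP (cat.), DMF, 40 °C
Reagents that add atoms: tert-butyldimethylsilyl chloride, CC(C)(C)[Si](C)(C)Cl
Why: Silylation with the silyl chloride and imidazole takes the chelated phenol but not the tertiary alcohol, which is too hindered for this reagent.

Step 6
Reactants: 7 2-(tert-butyldimethylsilyloxy)-3-(3-hydroxy-3-methylbutyl)-4,6-bis(methoxymethoxy)benzaldehyde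
Product: 8 2-(tert-butyldimethylsilyloxy)-4,6-bis(methoxymethoxy)-3-[3-methyl-3-(triethylsilyloxy)butyl]benzaldehyde
Conditions: Et3SiOTf, 2,6-lutidine, CH2Cl2, −78 °C
Reagents that add atoms: triethylsilyl trifluoromethanesulfonate, CC[Si](CC)(CC)OS(=O)(=O)C(F)(F)F
Why: A silyl triflate with a hindered pyridine base silylates the tertiary alcohol at low temperature, where the aryl MOM and TBS ethers and the aldehyde are not touched.

Step 7
Reactants: 9 2,4-dihydroxybenzaldehyde; 10 3-methylbut-2-enal
Product: 11 5-hydroxy-2,2-dimethyl-2H-chromene-6-carbaldehyde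
Conditions: ethylenediammonium diacetate (cat.), xylene, 140 °C
Reagents that add atoms: none
Why: Amine-salt-catalysed condensation of the enal at the ring carbon between the two oxygens followed by oxa-6π electrocyclisation through the unchelated 4-hydroxyl gives the angular chromene, the hydroxyl hydrogen-bonded to the aldehyde staying free.

Step 8
Reactants: 11 5-hydroxy-2,2-dimethyl-2H-chromene-6-carbaldehyde
Product: 12 5-(tert-butyldimethylsilyloxy)-2,2-dimethyl-2H-chromene-6-carbaldehyde
Conditions: TBSCl, imidazole, DMF, 25 °C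
Reagents that add atoms: tert-butyldimethylsilyl chloride, CC(C)(C)[Si](C)(C)Cl
Why: Standard silylation of a salicylaldehyde-type phenol.

Step 9
Reactants: 12 5-(tert-butyldimethylsilyloxy)-2,2-dimethyl-2H-chromene-6-carbaldehyde
Product: 13 [5-(tert-butyldimethylsilyloxy)-2,2-dimethyl-2H-chromen-6-yl]methanol
Conditions: NaBH4, MeOH/THF, 0 °C
Reagents that add atoms: none
Why: Borohydride 1,2-reduction of the aldehyde at 0 °C with a short reaction time should avoid O-to-O silyl migration and leaves the chromene alkene alone.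

Step 10
Reactants: 13 [5-(tert-butyldimethylsilyloxy)-2,2-dimethyl-2H-chromen-6-yl]methanol
Product: 14 5-(tert-butyldimethylsilyloxy)-6-(chloromethyl)-2,2-dimethyl-2H-chromene
Conditions: PPh3, N-chlorosuccinimide, THF, 0 to 25 °C; used at once without chromatography
Reagents that add atoms: N-chlorosuccinimide, O=C1CCC(=O)N1Cl
Why: Appel-type chlorination through the alkoxyphosphonium salt proceeds under neutral conditions, which the silyl ether and the electron-rich, ionisation-prone benzylic chloride require.

Step 11
Reactants: 14 5-(tert-butyldimethylsilyloxy)-6-(chloromethyl)-2,2-dimethyl-2H-chromene; 8 2-(tert-butyldimethylsilyloxy)-4,6-bis(methoxymethoxy)-3-[3-methyl-3-(triethylsilyloxy)butyl]benzaldehyde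
Product: 16 racemic 1-{2-(tert-butyldimethylsilyloxy)-4,6-bis(methoxymethoxy)-3-[3-methyl-3-(triethylsilyloxy)butyl]phenyl}-2-[5-(tert-butyldimethylsilyloxy)-2,2-dimethyl-2H-chromen-6-yl]ethanol, via benzylzinc chloride 15 (not isolated)
Conditions: Zn dust, LiCl, THF, 25 °C; then 8, MgCl2, THF, 0 to 25 °C; aq NH4Cl
Reagents that add atoms: none
Why: LiCl-promoted insertion of zinc into the benzylic chloride gives a benzylzinc chloride that adds to the aldehyde under MgCl2 activation, and the covalent zinc alkoxide should not trigger silyl migration from the neighbouring aryl silyl ether; the new carbinol centre is formed without control and is removed in step 12.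

Step 12
Reactants: 16 racemic carbinol
Product: 17 1-{2-(tert-butyldimethylsilyloxy)-4,6-bis(methoxymethoxy)-3-[3-methyl-3-(triethylsilyloxy)butyl]phenyl}-2-[5-(tert-butyldimethylsilyloxy)-2,2-dimethyl-2H-chromen-6-yl]ethanone
Conditions: Dess–Martin periodinane, NaHCO3, CH2Cl2, 0 to 25 °C
Reagents that add atoms: none
Why: Buffered Dess–Martin oxidation converts the secondary benzylic alcohol into the deoxybenzoin without touching silyl ethers, acetals or the chromene.

Step 13
Reactants: 17 deoxybenzoin
Product: 18 2-diazo-1-{2-(tert-butyldimethylsilyloxy)-4,6-bis(methoxymethoxy)-3-[3-methyl-3-(triethylsilyloxy)butyl]phenyl}-2-[5-(tert-butyldimethylsilyloxy)-2,2-dimethyl-2H-chromen-6-yl]ethanone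
Conditions: 4-acetamidobenzenesulfonyl azide, DBU, dry MeCN, 0 to 25 °C
Reagents that add atoms: 4-acetamidobenzenesulfonyl azide, CC(=O)Nc1ccc(cc1)S(=O)(=O)N=[N+]=[N-]
Why: Regitz diazo transfer works directly on the methylene of a deoxybenzoin because it is activated by both the ketone and the aryl group, and anhydrous conditions protect the aryl silyl ethers from DBU.

Step 14
Reactants: 18 diazo ketone
Product: 20 5-(tert-butyldimethylsilyloxy)-3-[5-(tert-butyldimethylsilyloxy)-2,2-dimethyl-2H-chromen-6-yl]-7-(methoxymethoxy)-6-[3-methyl-3-(triethylsilyloxy)butyl]-4H-chromen-4-one, via 2-methoxyisoflavanone 19 (not isolated)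
Conditions: Rh2(OAc)4 (2 mol%), CH2Cl2, 40 °C, slow addition of 18 to high dilution; then DBU, 25 °C
Reagents that add atoms: none
Why: Proposed new method: dirhodium tetraacetate (divalent rhodium) should expel N2 from 18 to give a donor/acceptor carbenoid at C3, which inserts through a three-centre transition state with hydride-transfer character into a C–H bond of the acetal methylene on the C8a oxygen, six atoms away, to form the C2–C3 bond and isoflavanone 19, from which DBU removes the acidic C3 hydrogen and expels methoxide to leave the chromone. The closest known reaction type is the Rh2(OAc)4-catalysed intramolecular C–H insertion of ortho-alkoxyaryl α-diazo ketones next to the ether oxygen to give chroman-4-ones, and insertion into an acetal O–CH2–O group has not been shown. Ring C closes as a six-membered ring by 1,6-C–H insertion, a five-membered insertion being impossible because the fifth atom is the ether oxygen. The two stereocentres of 19 (C2 and C3) become trigonal in 20, so no stereocontrol is needed. The step needs insertion at the acetal C–H in preference to attack on the aryl ether oxygen (oxonium ylide, then 1,2-shift to a benzofuranone) and to other C–H bonds: the methylene between two oxygens offers the most electron-rich C–H bonds within reach, the other ortho oxygen (C5) is a bulky and weakly basic silyl ether, the C7 MOM group is meta to the acyl carbon and cannot reach the carbenoid, high dilution suppresses intermolecular cyclopropanation of the chromene, and Rh2(O2CCPh3)4 is substituted if ylide products appear.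

Step 15
Reactants: 20 7-O-MOM isoflavone
Product: 22 5-(tert-butyldimethylsilyloxy)-3-[5-(tert-butyldimethylsilyloxy)-2,2-dimethyl-2H-chromen-6-yl]-7-hydroxy-6-[3-methyl-3-(triethylsilyloxy)butyl]-4H-chromen-4-one, via 7-O-trimethylsilyl ether 21 (not isolated)
Conditions: Me3SiOTf, 2,2'-bipyridyl, CH2Cl2, 0 to 25 °C; then H2O
Reagents that add atoms: none
Why: Silyl triflate activation buffered by 2,2'-bipyridyl converts an aromatic MOM ether into the aryl trimethylsilyl ether without protic acid, and this labile ether is hydrolysed on aqueous quench while the TBS and TES ethers and the chromene remain.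

Step 16
Reactants: 22 7-hydroxy trisilyl isoflavone
Product: 23 Kanzonol T
Conditions: Bu4NF, AcOH, THF, 0 to 25 °C
Reagents that add atoms: none
Why: Fluoride cleaves the two aryl TBS ethers and the tertiary TES ether, acetic acid keeps the liberated phenoxides protonated, and the absence of strong acid prevents cyclisation of the tertiary alcohol onto a neighbouring phenol.

**Compound list**

1 | phloroglucinol | Oc1cc(O)cc(O)c1 | starting material
2 | acrylic acid | C=CC(=O)O | starting material
3 | 5,7-dihydroxychroman-2-one | O=C1CCc2c(O)cc(O)cc2O1 | intermediate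
4 | 5,7-bis(methoxymethoxy)chroman-2-one | O=C1CCc2c(OCOC)cc(OCOC)cc2O1 | intermediate
5 | 2-(3-hydroxy-3-methylbutyl)-3,5-bis(methoxymethoxy)phenol | CC(C)(O)CCc1c(O)cc(OCOC)cc1OCOC | intermediate
6 | 2-hydroxy-3-(3-hydroxy-3-methylbutyl)-4,6-bis(methoxymethoxy)benzaldehyde | CC(C)(O)CCc1c(O)c(C=O)c(OCOC)cc1OCOC | intermediate
7 | 2-(tert-butyldimethylsilyloxy)-3-(3-hydroxy-3-methylbutyl)-4,6-bis(methoxymethoxy)benzaldehyde | CC(C)(O)CCc1c(O[Si](C)(C)C(C)(C)C)c(C=O)c(OCOC)cc1OCOC | intermediate
8 | 2-(tert-butyldimethylsilyloxy)-4,6-bis(methoxymethoxy)-3-[3-methyl-3-(triethylsilyloxy)butyl]benzaldehyde | CC[Si](CC)(CC)OC(C)(C)CCc1c(O[Si](C)(C)C(C)(C)C)c(C=O)c(OCOC)cc1OCOC | intermediate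
9 | 2,4-dihydroxybenzaldehyde | O=Cc1ccc(O)cc1O | starting material
10 | 3-methylbut-2-enal (prenal) | CC(C)=CC=O | starting material
11 | 5-hydroxy-2,2-dimethyl-2H-chromene-6-carbaldehyde | CC1(C)C=Cc2c(O)c(C=O)ccc2O1 | intermediate
12 | 5-(tert-butyldimethylsilyloxy)-2,2-dimethyl-2H-chromene-6-carbaldehyde | CC1(C)C=Cc2c(O[Si](C)(C)C(C)(C)C)c(C=O)ccc2O1 | intermediate
13 | [5-(tert-butyldimethylsilyloxy)-2,2-dimethyl-2H-chromen-6-yl]methanol | CC1(C)C=Cc2c(O[Si](C)(C)C(C)(C)C)c(CO)ccc2O1 | intermediate
14 | 5-(tert-butyldimethylsilyloxy)-6-(chloromethyl)-2,2-dimethyl-2H-chromene | CC1(C)C=Cc2c(O[Si](C)(C)C(C)(C)C)c(CCl)ccc2O1 | intermediate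
15 | {[5-(tert-butyldimethylsilyloxy)-2,2-dimethyl-2H-chromen-6-yl]methyl}zinc chloride (LiCl complex, formed in the flask) | CC1(C)C=Cc2c(O[Si](C)(C)C(C)(C)C)c(C[Zn]Cl)ccc2O1 | intermediate
16 | racemic 1-{2-(tert-butyldimethylsilyloxy)-4,6-bis(methoxymethoxy)-3-[3-methyl-3-(triethylsilyloxy)butyl]phenyl}-2-[5-(tert-butyldimethylsilyloxy)-2,2-dimethyl-2H-chromen-6-yl]ethanol | CC[Si](CC)(CC)OC(C)(C)CCc1c(O[Si](C)(C)C(C)(C)C)c(C(O)Cc2ccc3OC(C)(C)C=Cc3c2O[Si](C)(C)C(C)(C)C)c(OCOC)cc1OCOC | intermediate
17 | 1-{2-(tert-butyldimethylsilyloxy)-4,6-bis(methoxymethoxy)-3-[3-methyl-3-(triethylsilyloxy)butyl]phenyl}-2-[5-(tert-butyldimethylsilyloxy)-2,2-dimethyl-2H-chromen-6-yl]ethanone | CC[Si](CC)(CC)OC(C)(C)CCc1c(O[Si](C)(C)C(C)(C)C)c(C(=O)Cc2ccc3OC(C)(C)C=Cc3c2O[Si](C)(C)C(C)(C)C)c(OCOC)cc1OCOC | intermediate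
18 | 2-diazo-1-{2-(tert-butyldimethylsilyloxy)-4,6-bis(methoxymethoxy)-3-[3-methyl-3-(triethylsilyloxy)butyl]phenyl}-2-[5-(tert-butyldimethylsilyloxy)-2,2-dimethyl-2H-chromen-6-yl]ethanone (key-step precursor) | CC[Si](CC)(CC)OC(C)(C)CCc1c(O[Si](C)(C)C(C)(C)C)c(C(=O)C(=[N+]=[N-])c2ccc3OC(C)(C)C=Cc3c2O[Si](C)(C)C(C)(C)C)c(OCOC)cc1OCOC | intermediate
19 | 5-(tert-butyldimethylsilyloxy)-3-[5-(tert-butyldimethylsilyloxy)-2,2-dimethyl-2H-chromen-6-yl]-2-methoxy-7-(methoxymethoxy)-6-[3-methyl-3-(triethylsilyloxy)butyl]chroman-4-one (racemic diastereomer mixture at C2 and C3, formed in the flask) | CC[Si](CC)(CC)OC(C)(C)CCc1c(O[Si](C)(C)C(C)(C)C)c2C(=O)C(c3ccc4OC(C)(C)C=Cc4c3O[Si](C)(C)C(C)(C)C)C(OC)Oc2cc1OCOC | intermediate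
20 | 5-(tert-butyldimethylsilyloxy)-3-[5-(tert-butyldimethylsilyloxy)-2,2-dimethyl-2H-chromen-6-yl]-7-(methoxymethoxy)-6-[3-methyl-3-(triethylsilyloxy)butyl]-4H-chromen-4-one (key-step product) | CC[Si](CC)(CC)OC(C)(C)CCc1c(O[Si](C)(C)C(C)(C)C)c2c(=O)c(-c3ccc4OC(C)(C)C=Cc4c3O[Si](C)(C)C(C)(C)C)coc2cc1OCOC | intermediate
21 | 5-(tert-butyldimethylsilyloxy)-3-[5-(tert-butyldimethylsilyloxy)-2,2-dimethyl-2H-chromen-6-yl]-6-[3-methyl-3-(triethylsilyloxy)butyl]-7-(trimethylsilyloxy)-4H-chromen-4-one (formed in the flask) | CC[Si](CC)(CC)OC(C)(C)CCc1c(O[Si](C)(C)C(C)(C)C)c2c(=O)c(-c3ccc4OC(C)(C)C=Cc4c3O[Si](C)(C)C(C)(C)C)coc2cc1O[Si](C)(C)C | intermediate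
22 | 5-(tert-butyldimethylsilyloxy)-3-[5-(tert-butyldimethylsilyloxy)-2,2-dimethyl-2H-chromen-6-yl]-7-hydroxy-6-[3-methyl-3-(triethylsilyloxy)butyl]-4H-chromen-4-one | CC[Si](CC)(CC)OC(C)(C)CCc1c(O[Si](C)(C)C(C)(C)C)c2c(=O)c(-c3ccc4OC(C)(C)C=Cc4c3O[Si](C)(C)C(C)(C)C)coc2cc1O | intermediate
23 | Kanzonol T, 5,7-dihydroxy-3-(5-hydroxy-2,2-dimethyl-2H-chromen-6-yl)-6-(3-hydroxy-3-methylbutyl)-4H-chromen-4-one | CC(C)(O)CCc1c(O)cc2occ(-c3ccc4c(c3O)C=CC(C)(C)O4)c(=O)c2c1O | target

**Step count**

Total: 16 steps. Longest linear sequence: 12 steps (steps 1 to 6, then 11 to 16); the ring B branch is steps 7 to 10.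

**Steps most likely to fail, with fallbacks**

Step 14 (key step). The carbenoid may be captured by the aryl ether oxygen instead of the acetal C–H, so that an oxonium ylide forms and rearranges by 1,2-shift, or the carbenoid may dimerise. The fallback uses known chemistry, sets out from ketone 17 and returns to the route at isoflavone 20. MgBr2·OEt2 in CH2Cl2 at 0 °C should cleave only the acetal ortho to the ketone, because magnesium is held between the carbonyl and acetal oxygens, giving 2-hydroxydeoxybenzoin F1. Heating with N,N-dimethylformamide dimethyl acetal in toluene at 80 °C should give enaminone F2, which closes onto the free phenol with loss of dimethylamine to give 20. In this classical formylative closure C2 comes from the amide acetal, and steps 13 and 14 are bypassed.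

Step 11. Addition to the doubly ortho-substituted, electron-rich aldehyde may be slow, the labile benzylic chloride may homocouple or decompose during zinc insertion, and silyl migration in the alkoxide is conceivable. The fallback sets out from aldehyde 8 and returns at ketone 17, bypassing carbinol 16 and step 12. Pinnick oxidation (NaClO2, NaH2PO4, 2-methyl-2-butene, t-BuOH/H2O) should give benzoic acid F3. 1-Chloro-N,N,2-trimethylpropenylamine in CH2Cl2 converts it under neutral conditions into acid chloride F4. Negishi acylation of benzylzinc chloride 15 with F4 and Pd(PPh3)4 (zerovalent palladium) in THF should then give 17 irreversibly.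

Step 15. Activation of the acetal may be incomplete, or silyl exchange may occur at the aryl TBS or tertiary TES ethers. The fallback sets out from 20 and returns at target 23, bypassing 22. Bu4NF and AcOH in THF first remove the three silyl groups to give 7-O-methoxymethyl Kanzonol T F5. The remaining acetal sits on the most acidic phenol (vinylogous to the C4 carbonyl) and should be removed by transacetalisation with pyridinium p-toluenesulfonate in MeOH at 50 °C, a buffer too weak to ionise the tertiary alcohol.

**Further compounds**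

F1 | step 14 | 1-{2-(tert-butyldimethylsilyloxy)-6-hydroxy-4-(methoxymethoxy)-3-[3-methyl-3-(triethylsilyloxy)butyl]phenyl}-2-[5-(tert-butyldimethylsilyloxy)-2,2-dimethyl-2H-chromen-6-yl]ethanone | CC[Si](CC)(CC)OC(C)(C)CCc1c(O[Si](C)(C)C(C)(C)C)c(C(=O)Cc2ccc3OC(C)(C)C=Cc3c2O[Si](C)(C)C(C)(C)C)c(O)cc1OCOC
F2 | step 14 | 1-{2-(tert-butyldimethylsilyloxy)-6-hydroxy-4-(methoxymethoxy)-3-[3-methyl-3-(triethylsilyloxy)butyl]phenyl}-2-[5-(tert-butyldimethylsilyloxy)-2,2-dimethyl-2H-chromen-6-yl]-3-(dimethylamino)prop-2-en-1-one | CC[Si](CC)(CC)OC(C)(C)CCc1c(O[Si](C)(C)C(C)(C)C)c(C(=O)C(=CN(C)C)c2ccc3OC(C)(C)C=Cc3c2O[Si](C)(C)C(C)(C)C)c(O)cc1OCOC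
F3 | step 11 | 2-(tert-butyldimethylsilyloxy)-4,6-bis(methoxymethoxy)-3-[3-methyl-3-(triethylsilyloxy)butyl]benzoic acid | CC[Si](CC)(CC)OC(C)(C)CCc1c(O[Si](C)(C)C(C)(C)C)c(C(=O)O)c(OCOC)cc1OCOC
F4 | step 11 | 2-(tert-butyldimethylsilyloxy)-4,6-bis(methoxymethoxy)-3-[3-methyl-3-(triethylsilyloxy)butyl]benzoyl chloride | CC[Si](CC)(CC)OC(C)(C)CCc1c(O[Si](C)(C)C(C)(C)C)c(C(=O)Cl)c(OCOC)cc1OCOC
F5 | step 15 | 7-O-methoxymethyl Kanzonol T | CC(C)(O)CCc1c(OCOC)cc2occ(-c3ccc4c(c3O)C=CC(C)(C)O4)c(=O)c2c1O
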